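**Retrosynthetic overview**
- The (Z)-γ-acetoxy-enal unit AcOCH2–C=C–CHO on the cyclopentene is a ring-opened butenolide. The target is therefore traced back (double Swern oxidation, desilylation, regioselective acetylation, lactone reduction) to a cyclopentene-fused butenolide that already carries the whole side chain.
- Key disconnection: the ring bond between the side-chain-bearing methine (cyclopentene C-3) and the neighbouring ring CH2 (C-4). It is made by a vinylcyclopropane → cyclopentene ring expansion of an α-alkylidene γ-lactone with a spiro-cyclopropane next to the alkylidene carbon.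
- Enabling feature: the tetrasubstituted C-1=C-2 alkene of the cyclopentene is flanked by the allylic methine C-3 and by the C-4H2–C-5H2 unit. This is exactly the pattern left by a 1-vinylcyclopropane (cyclopropane = C-1, C-4, C-5; vinyl = C-2=C-3), and the carbonyl on C-2 makes that alkene a good ligand for zerovalent nickel.
- The alkylidene lactone comes from an aldol condensation of 5-oxaspiro[2.4]heptan-6-one with an α-chiral aldehyde made from geranyl bromide (copper-catalysed three-carbon homologation, organocatalytic α-hydroxymethylation).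
- Ring order: cyclopropane and γ-lactone are bought; the cyclopentene is the only ring formed (step 7, consuming the cyclopropane); the lactone ring is opened afterwards.

Key step: step 7

Remark: 5-oxaspiro[2.4]heptan-6-one is treated as a purchasable building block, and catalyst-bound species of catalytic cycles (enamine, nickelacycle, acyl-enzyme) are transient and are not counted as compounds. TBS = tert-butyldimethylsilyl.

**Step 1**
Reactants: 1 geranyl bromide [(2E)-1-bromo-3,7-dimethylocta-2,6-diene]; 2 2-(2-bromoethyl)-1,3-dioxolane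
Product: 4 2-[(4E)-5,9-dimethyldeca-4,8-dien-1-yl]-1,3-dioxolane, via [2-(1,3-dioxolan-2-yl)ethyl]magnesium bromide 3 (not isolated)
Conditions: Mg, THF, 25 °C; then 1, Li2CuCl4 (3 mol %), THF, −78 → 0 °C
Reagents that add atoms: none
Why: Copper-catalysed cross-coupling of a primary alkyl Grignard reagent with an allylic bromide, which should proceed by direct substitution at the primary allylic carbon because the other allyl terminus is fully substituted, keeping the E-alkene; no stereocentre is formed.

**Step 2**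
Reactants: 4 2-[(4E)-5,9-dimethyldeca-4,8-dien-1-yl]-1,3-dioxolane
Product: 5 (5E)-6,10-dimethylundeca-5,9-dienal
Conditions: 1 M HCl, THF, 25 °C
Reagents that add atoms: water, O
Why: Acid-catalysed acetal hydrolysis, with dilute acid at room temperature chosen so that the two trisubstituted alkenes are not protonated.

**Step 3**
Reactants: 5 (5E)-6,10-dimethylundeca-5,9-dienal
Product: 6 (2R,5E)-2-(hydroxymethyl)-6,10-dimethylundeca-5,9-dienal
Conditions: aq. CH2O (37 %), (S)-α,α-diphenylprolinol trimethylsilyl ether (10 mol %), pH 7 buffer (NaH2PO4/Na2HPO4), toluene, 25 °C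
Reagents that add atoms: formaldehyde, C=O
Why: Enamine-catalysed cross-aldol reaction with formaldehyde (direct organocatalytic α-hydroxymethylation), in which the E-enamine is attacked on the face away from the CPh2(OSiMe3) group of the (S)-catalyst and should thereby give the 2R stereocentre.

**Step 4**
Reactants: 6 (2R,5E)-2-(hydroxymethyl)-6,10-dimethylundeca-5,9-dienal
Product: 7 (2R,5E)-2-[(TBS-oxy)methyl]-6,10-dimethylundeca-5,9-dienal
Conditions: TBSCl, imidazole, CH2Cl2, 0 °C
Reagents that add atoms: tert-butyldimethylsilyl chloride, CC(C)(C)[Si](C)(C)Cl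
Why: Silylation of the primary alcohol under weakly basic conditions at 0 °C, which caps the β-hydroxy aldehyde before it can dehydrate or epimerise.

**Step 5**
Reactants: 8 5-oxaspiro[2.4]heptan-6-one; 7 (2R,5E)-2-[(TBS-oxy)methyl]-6,10-dimethylundeca-5,9-dienal
Product: 10 7-[(2R,5E)-1-hydroxy-2-[(TBS-oxy)methyl]-6,10-dimethylundeca-5,9-dien-1-yl]-5-oxaspiro[2.4]heptan-6-one (mixture at the two new centres), via lithium 5-oxaspiro[2.4]hept-6-en-6-olate 9 (not isolated)
Conditions: LiN(i-Pr)2, THF, −78 °C; then 7, −78 °C; AcOH quench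
Reagents that add atoms: none
Why: Lithium-enolate aldol addition, in which 1,2-addition at −78 °C is faster than enolisation of the α-branched aldehyde, so the side-chain stereocentre is kept while the two new centres are erased in step 6.

**Step 6**
Reactants: 10 aldol adduct
Product: 12 (7E)-7-[(2S,5E)-2-[(TBS-oxy)methyl]-6,10-dimethylundeca-5,9-dien-1-ylidene]-5-oxaspiro[2.4]heptan-6-one, via mesylate 11 (not isolated)
Conditions: MsCl, Et3N, CH2Cl2, 0 °C; then DBU, 25 °C
Reagents that add atoms: none
Why: Mesylation followed by E1cB elimination, which should give the thermodynamically preferred E-alkylidene lactone (side chain anti to the carbonyl) without touching the allylic stereocentre, whose descriptor changes from R to S only through the priority rules.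

**Step 7**
Reactants: 12 (7E)-7-[(2S,5E)-2-[(TBS-oxy)methyl]-6,10-dimethylundeca-5,9-dien-1-ylidene]-5-oxaspiro[2.4]heptan-6-one
Product: 13 (6R)-6-[(2S,5E)-1-(TBS-oxy)-6,10-dimethylundeca-5,9-dien-2-yl]-3,4,5,6-tetrahydro-1H-cyclopenta[c]furan-1-one
Conditions: Ni(cod)2 (10 mol %), the enantiomer of trans-1,3-bis(2-isopropylphenyl)-4,5-diphenylimidazolidin-2-ylidene (12 mol %, from its HBF4 salt and KOt-Bu) that gives the 6R product, toluene, 60 °C
Reagents that add atoms: none
Why: Proposed new method: zerovalent nickel bound to the electron-poor exocyclic alkene of 12 should insert into a proximal spiro-carbon–CH2 bond of the cyclopropane (releasing about 27 kcal/mol of ring strain) to give an η3-allyl/η1-alkyl six-membered nickelacycle, and C(sp3)–C(sp3) reductive elimination between the Ni–CH2 carbon and the allyl terminus (the former alkene CH) then forms the key bond together with the tetrasubstituted, lactone-conjugated ring alkene. The closest known reaction is the Ni(cod)2/N-heterocyclic-carbene-catalysed vinylcyclopropane-to-cyclopentene rearrangement, established with achiral carbenes; new here are the α-cyclopropyl-α,β-unsaturated lactone substrate and the use of a chiral carbene for face selection. The cyclopentene closes as a formal 1,3-shift, that is, a five-membered ring formed by reductive elimination from the six-membered metallacycle, while the butenolide ring is carried through unchanged. The single new stereocentre (C-6 of 13) is to be set by the ligand: the two allylnickel diastereomers should interconvert by η3–η1–η3 slippage (which also makes the E/Z purity of 12 unimportant), the chiral carbene pocket selecting the one that eliminates to the 6R product, whereas the existing side-chain centre carries two sterically similar CH2 arms and should exert little bias of its own. The step needs C–C reductive elimination rather than β-hydride elimination to open-chain dienes (secured by the bulky carbene), reaction only at the strained ring next to the nickel-binding enoate and not at the isolated trisubstituted alkenes, and face selectivity (secured by the choice of ligand antipode, to be fixed in a screen of both enantiomers).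

**Step 8**
Reactants: 13 cyclopentene-fused butenolide
Product: 14 [(3R)-3-[(2S,5E)-1-(TBS-oxy)-6,10-dimethylundeca-5,9-dien-2-yl]cyclopent-1-ene-1,2-diyl]dimethanol
Conditions: i-Bu2AlH (4 equiv), CH2Cl2, −78 → 0 °C
Reagents that add atoms: none
Why: Hydride reduction of the butenolide through the lactol to the (Z)-ene-1,4-diol (1,2-reduction, the tetrasubstituted alkene resisting conjugate reduction), with silyl ether and isolated alkenes inert to i-Bu2AlH.

**Step 9**
Reactants: 14 ene-diol
Product: 15 [(3R)-2-(hydroxymethyl)-3-[(2S,5E)-1-(TBS-oxy)-6,10-dimethylundeca-5,9-dien-2-yl]cyclopent-1-en-1-yl]methyl acetate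
Conditions: immobilised Candida antarctica lipase B, vinyl acetate, t-BuOMe, 25 °C
Reagents that add atoms: vinyl acetate, CC(=O)OC=C
Why: Lipase-catalysed transesterification with an enol ester (irreversible acyl transfer through the acyl-enzyme), which should acylate the less hindered primary alcohol, that is, the CH2OH on the ring carbon remote from the branched C-3 substituent.

**Step 10**
Reactants: 15 mono-acetate
Product: 16 [(3R)-2-(hydroxymethyl)-3-[(2S,5E)-1-hydroxy-6,10-dimethylundeca-5,9-dien-2-yl]cyclopent-1-en-1-yl]methyl acetate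
Conditions: HF·pyridine, pyridine, THF, 0 → 25 °C
Reagents that add atoms: none
Why: Fluoride-induced cleavage of the primary silyl ether under buffered, mildly acidic conditions that should leave the acetate in place and avoid base-promoted 1,4-acetyl migration.

**Step 11**
Reactants: 16 diol acetate
Product: 17 [(3R)-2-formyl-3-[(2S,5E)-6,10-dimethyl-1-oxoundeca-5,9-dien-2-yl]cyclopent-1-en-1-yl]methyl acetate (target)
Conditions: (COCl)2, DMSO, CH2Cl2, −78 °C; then i-Pr2NEt, −78 → −20 °C
Reagents that add atoms: none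
Why: Swern oxidation, which converts both primary alcohols into alkoxysulfonium ions before base is added, so that the 1,5-dialdehyde forms without passing through a lactol that could be over-oxidised, while the hindered base at low temperature should keep the α-formyl stereocentre intact.

**Compound list**
1 | geranyl bromide, (2E)-1-bromo-3,7-dimethylocta-2,6-diene | CC(C)=CCC/C(C)=C/CBr | starting material
2 | 2-(2-bromoethyl)-1,3-dioxolane | BrCCC1OCCO1 | starting material
3 | [2-(1,3-dioxolan-2-yl)ethyl]magnesium bromide | Br[Mg]CCC1OCCO1 | intermediate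
4 | 2-[(4E)-5,9-dimethyldeca-4,8-dien-1-yl]-1,3-dioxolane | CC(C)=CCC/C(C)=C/CCCC1OCCO1 | intermediate
5 | (5E)-6,10-dimethylundeca-5,9-dienal | O=CCCC/C=C(\C)CCC=C(C)C | intermediate
6 | (2R,5E)-2-(hydroxymethyl)-6,10-dimethylundeca-5,9-dienal | O=C[C@@H](CO)CC/C=C(\C)CCC=C(C)C | intermediate
7 | (2R,5E)-2-[(TBS-oxy)methyl]-6,10-dimethylundeca-5,9-dienal | O=C[C@@H](CO[Si](C)(C)C(C)(C)C)CC/C=C(\C)CCC=C(C)C | intermediate
8 | 5-oxaspiro[2.4]heptan-6-one | O=C1CC2(CC2)CO1 | starting material
9 | lithium 5-oxaspiro[2.4]hept-6-en-6-olate | [Li]OC1=CC2(CC2)CO1 | intermediate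
10 | 7-[(2R,5E)-1-hydroxy-2-[(TBS-oxy)methyl]-6,10-dimethylundeca-5,9-dien-1-yl]-5-oxaspiro[2.4]heptan-6-one (mixture at C-7 and the carbinol carbon) | O=C1OCC2(CC2)C1C(O)[C@@H](CO[Si](C)(C)C(C)(C)C)CC/C=C(\C)CCC=C(C)C | intermediate
11 | methanesulfonate of 10 at the carbinol oxygen (same mixture) | O=C1OCC2(CC2)C1C(OS(C)(=O)=O)[C@@H](CO[Si](C)(C)C(C)(C)C)CC/C=C(\C)CCC=C(C)C | intermediate
12 | (7E)-7-[(2S,5E)-2-[(TBS-oxy)methyl]-6,10-dimethylundeca-5,9-dien-1-ylidene]-5-oxaspiro[2.4]heptan-6-one | O=C1OCC2(CC2)/C1=C\[C@@H](CO[Si](C)(C)C(C)(C)C)CC/C=C(\C)CCC=C(C)C | intermediate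
13 | (6R)-6-[(2S,5E)-1-(TBS-oxy)-6,10-dimethylundeca-5,9-dien-2-yl]-3,4,5,6-tetrahydro-1H-cyclopenta[c]furan-1-one | O=C1OCC2=C1[C@@H]([C@@H](CO[Si](C)(C)C(C)(C)C)CC/C=C(\C)CCC=C(C)C)CC2 | intermediate
14 | [(3R)-3-[(2S,5E)-1-(TBS-oxy)-6,10-dimethylundeca-5,9-dien-2-yl]cyclopent-1-ene-1,2-diyl]dimethanol | OCC1=C(CO)[C@@H]([C@@H](CO[Si](C)(C)C(C)(C)C)CC/C=C(\C)CCC=C(C)C)CC1 | intermediate
15 | [(3R)-2-(hydroxymethyl)-3-[(2S,5E)-1-(TBS-oxy)-6,10-dimethylundeca-5,9-dien-2-yl]cyclopent-1-en-1-yl]methyl acetate | CC(=O)OCC1=C(CO)[C@@H]([C@@H](CO[Si](C)(C)C(C)(C)C)CC/C=C(\C)CCC=C(C)C)CC1 | intermediate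
16 | [(3R)-2-(hydroxymethyl)-3-[(2S,5E)-1-hydroxy-6,10-dimethylundeca-5,9-dien-2-yl]cyclopent-1-en-1-yl]methyl acetate | CC(=O)OCC1=C(CO)[C@@H]([C@@H](CO)CC/C=C(\C)CCC=C(C)C)CC1 | intermediate
17 | [(3R)-2-formyl-3-[(2S,5E)-6,10-dimethyl-1-oxoundeca-5,9-dien-2-yl]cyclopent-1-en-1-yl]methyl acetate | CC(=O)OCC1=C(C=O)[C@@H]([C@@H](C=O)CC/C=C(\C)CCC=C(C)C)CC1 | target

**Step count and risks**
Total step count: 11. Longest linear sequence: 11 steps (from geranyl bromide 1; lactone 8 enters at step 5).

Steps most likely to fail: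

1. Step 7 (proposed new method). What may go wrong: poor facial selection at the allylnickel stage, or β-hydride elimination to open-chain dienes outrunning ring closure. Fallback: give up catalyst control and rely on the side-chain stereocentre already present to make the two ring epimers separable. Setting out from 12, the known achiral protocol (Ni(cod)2 with 1,3-bis(2,6-diisopropylphenyl)imidazol-2-ylidene, toluene, 60 °C) should give 13 together with its ring epimer, (6S)-6-[(2S,5E)-1-(TBS-oxy)-6,10-dimethylundeca-5,9-dien-2-yl]-3,4,5,6-tetrahydro-1H-cyclopenta[c]furan-1-one F1. The two are diastereomers and are separated by chromatography, and the route is rejoined at 13.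

2. Step 9. What may go wrong: acyl transfer to the wrong allylic hydroxyl, or double acylation. Fallback: distinguish the two allylic oxygens by oxidation level, using the lactone itself. Setting out from 13:
   - Me(MeO)NH·HCl/AlMe3 (CH2Cl2, 0 → 25 °C) opens the butenolide to (5R)-5-[(2S,5E)-1-(TBS-oxy)-6,10-dimethylundeca-5,9-dien-2-yl]-2-(hydroxymethyl)-N-methoxy-N-methylcyclopent-1-ene-1-carboxamide F2.
   - Ac2O/pyridine/DMAP gives [(3R)-3-[(2S,5E)-1-(TBS-oxy)-6,10-dimethylundeca-5,9-dien-2-yl]-2-[methoxy(methyl)carbamoyl]cyclopent-1-en-1-yl]methyl acetate F3.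
   - Cp2Zr(H)Cl (THF, 25 °C) reduces the amide, without touching the acetate, to [(3R)-3-[(2S,5E)-1-(TBS-oxy)-6,10-dimethylundeca-5,9-dien-2-yl]-2-formylcyclopent-1-en-1-yl]methyl acetate F4.
   - NaBH4/CeCl3 (MeOH, −40 °C) returns the allylic alcohol, which is 15, where the route is rejoined. Rejoining there keeps the final double Swern oxidation and avoids handling a free hydroxy-aldehyde.

3. Step 3. What may go wrong: dehydration or oligomerisation of the β-hydroxy aldehyde, and erosion of enantiopurity by enolisation during isolation. Fallback: auxiliary control in place of organocatalysis. Setting out from 5: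
   - NaClO2/NaH2PO4/2-methyl-2-butene gives (5E)-6,10-dimethylundeca-5,9-dienoic acid F5.
   - Pivaloyl chloride/Et3N, then the lithium salt of (S)-4-benzyl-1,3-oxazolidin-2-one (from n-BuLi), gives (4S)-4-benzyl-3-[(5E)-6,10-dimethylundeca-5,9-dienoyl]-1,3-oxazolidin-2-one F6.
   - Titanium-enolate hydroxymethylation (TiCl4, i-Pr2NEt, then 1,3,5-trioxane/TiCl4, CH2Cl2, 0 °C), anti to the benzyl group, gives (4S)-4-benzyl-3-[(2R,5E)-2-(hydroxymethyl)-6,10-dimethylundeca-5,9-dienoyl]-1,3-oxazolidin-2-one F7.
   - TBSCl/imidazole gives (4S)-4-benzyl-3-[(2R,5E)-2-[(TBS-oxy)methyl]-6,10-dimethylundeca-5,9-dienoyl]-1,3-oxazolidin-2-one F8.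
   - LiBH4 (THF/MeOH, 0 °C) removes the auxiliary to give (2S,5E)-2-[(TBS-oxy)methyl]-6,10-dimethylundeca-5,9-dien-1-ol F9.
   - Dess–Martin periodinane (CH2Cl2, 0 °C) oxidises F9 to 7, where the route is rejoined.

**Further compounds**
F1 | step 7 | (6S)-6-[(2S,5E)-1-(TBS-oxy)-6,10-dimethylundeca-5,9-dien-2-yl]-3,4,5,6-tetrahydro-1H-cyclopenta[c]furan-1-one | O=C1OCC2=C1[C@H]([C@@H](CO[Si](C)(C)C(C)(C)C)CC/C=C(\C)CCC=C(C)C)CC2
F2 | step 9 | (5R)-5-[(2S,5E)-1-(TBS-oxy)-6,10-dimethylundeca-5,9-dien-2-yl]-2-(hydroxymethyl)-N-methoxy-N-methylcyclopent-1-ene-1-carboxamide | OCC1=C(C(=O)N(C)OC)[C@@H]([C@@H](CO[Si](C)(C)C(C)(C)C)CC/C=C(\C)CCC=C(C)C)CC1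
F3 | step 9 | [(3R)-3-[(2S,5E)-1-(TBS-oxy)-6,10-dimethylundeca-5,9-dien-2-yl]-2-[methoxy(methyl)carbamoyl]cyclopent-1-en-1-yl]methyl acetate | CC(=O)OCC1=C(C(=O)N(C)OC)[C@@H]([C@@H](CO[Si](C)(C)C(C)(C)C)CC/C=C(\C)CCC=C(C)C)CC1
F4 | step 9 | [(3R)-3-[(2S,5E)-1-(TBS-oxy)-6,10-dimethylundeca-5,9-dien-2-yl]-2-formylcyclopent-1-en-1-yl]methyl acetate | CC(=O)OCC1=C(C=O)[C@@H]([C@@H](CO[Si](C)(C)C(C)(C)C)CC/C=C(\C)CCC=C(C)C)CC1
F5 | step 3 | (5E)-6,10-dimethylundeca-5,9-dienoic acid | OC(=O)CCC/C=C(\C)CCC=C(C)C
F6 | step 3 | (4S)-4-benzyl-3-[(5E)-6,10-dimethylundeca-5,9-dienoyl]-1,3-oxazolidin-2-one | O=C(CCC/C=C(\C)CCC=C(C)C)N1[C@@H](Cc2ccccc2)COC1=O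
F7 | step 3 | (4S)-4-benzyl-3-[(2R,5E)-2-(hydroxymethyl)-6,10-dimethylundeca-5,9-dienoyl]-1,3-oxazolidin-2-one | O=C([C@@H](CO)CC/C=C(\C)CCC=C(C)C)N1[C@@H](Cc2ccccc2)COC1=O
F8 | step 3 | (4S)-4-benzyl-3-[(2R,5E)-2-[(TBS-oxy)methyl]-6,10-dimethylundeca-5,9-dienoyl]-1,3-oxazolidin-2-one | O=C([C@@H](CO[Si](C)(C)C(C)(C)C)CC/C=C(\C)CCC=C(C)C)N1[C@@H](Cc2ccccc2)COC1=O
F9 | step 3 | (2S,5E)-2-[(TBS-oxy)methyl]-6,10-dimethylundeca-5,9-dien-1-ol | OC[C@@H](CO[Si](C)(C)C(C)(C)C)CC/C=C(\C)CCC=C(C)C
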